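Two constants read from Saturday's run carry our estimate of the end of west and south-west, and we count everything in fractions of the charge.

| flask | first end groups | second end groups | remark | time |
|---|---|---|---|---|
| Saturday's | 20 mM | 20 mM | run made earlier |  |
| Tuesday's | 28 mM | 20 mM | run made earlier |  |
| Friday's | 44 mM | 20 mM | run made earlier |  |
| west | 20 mM | 20.0 mM | everything together at the start | 20 h |
| south | 20 mM | 20.0 mM (fed, over 8.0 h) | all else is in the flask from the start; the feed brings no volume worth counting | 20 h |
| south-west | 20 mM (fed, over 8.0 h) | 20.0 mM | all else is in the flask from the start; the feed brings no volume worth counting | 20 h |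

| run | time / h | links / % | rings / % |
|---|---|---|---|
| Saturday's | 2.00 | 18.5 | 3.4 |
| Saturday's | 4.00 | 18.1 | 6.8 |
| Saturday's | 6.00 | 17.3 | 11.0 |
| Saturday's | 8.00 | 15.9 | 14.5 |
| Saturday's | 10.0 | 14.0 | 17.9 |
| Saturday's | 12.0 | 12.8 | 20.8 |
| Tuesday's | 1.00 | 17.7 | 1.9 |
| Tuesday's | 3.00 | 17.1 | 5.2 |
| Tuesday's | 6.00 | 15.1 | 10.6 |
| Tuesday's | 8.00 | 14.3 | 14.3 |
| Tuesday's | 12.0 | 11.5 | 20.6 |
| Tuesday's | 15.0 | 10.2 | 26.1 |
| Friday's | 2.50 | 16.0 | 5.3 |
| Friday's | 5.00 | 12.4 | 9.5 |
| Friday's | 8.00 | 10.4 | 14.4 |
| Friday's | 10.0 | 8.0 | 18.5 |
| Friday's | 12.0 | 7.8 | 22.3 |
| Friday's | 15.0 | 5.7 | 26.3 |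

(scatter of a reading: 0.5 percentage points)

- candidate steps: first end groups + second end groups <-> links; first end groups + second end groups -> rings

1. the flask that comes out highest in share of links in links plus rings, or "all alike" when all lie within 1.5 percentage points (west / south / south-west / all alike)
2. share of links in links plus rings at the end, west
3. share of links in links plus rings at the end, south
4. share of links in links plus rings at the end, south-west

The first constant is the link number, links over the product of the free fractions of the two end groups, 0.328 at 8.00 h and 0.303 at 2.00 h, so we treat links as a rapid pre-equilibrium. The second is the ring constant, rings gained per hour up to the last reading over the free fraction of first end groups at 6.00 h, 0.0242 h⁻¹. To the last reading, rings gained 0.0173 h⁻¹, 0.0174 h⁻¹ and 0.0175 h⁻¹ of the first end groups charged on Saturday, Tuesday and Friday.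

West repeats Saturday's charge, so we carry rings from the last reading to 20 h, holding the free fraction of that reading, and reach 0.336. The link number then leaves a free fraction of 0.560 and a link share of 23.5 %. South-west's feed takes about 4.00 h off the exposure of first end groups, giving rings of 0.269, a free fraction of 0.609 and a share of 31.2 %. We put south at or just under west. Leave the south-west feed at 8.0 h, since those hours lift its share above west.

The forecast gives 23 %, 21.8 % and 29.5 % for west, south and south-west and names south-west, holding, with A for first end groups, that there “A stays starved early”. It differs from our south-west by 1.7 percentage points.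

The flasks give 24.3 %, 22.9 % and 31.0 %, with south-west highest.

    first end groups + second end groups ⇌ links (K = 16.0 L mol⁻¹, k = 97.0 L mol⁻¹ h⁻¹)
    first end groups + second end groups → rings, rate k2*[first end groups] as long as [second end groups] is above zero (k = 0.0240 h⁻¹)

In south, the link step relaxes, both ways together, with a half-life of 0.0842 h at 20.0 h, short against the run's 20 h. There the link number times the free fractions at 20.0 h gives 10.3 %, and links stand at 10.1 %. South left until 72.0 h holds free fractions of 20.2 %, the link number then gives 1.34 %, and links stand at 1.32 %.

The data were generated by integration with made-up constants; the scatter is artificial.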